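**Strategy.** The target is numbered as a bicyclo[3.2.1]oct-3-ene-2,8-dione (C1 prenyl bridgehead, C5 methyl bridgehead, C6 carbinol-bearing CH, C7 CH2, C8 bridging ketone). Everything rests on disconnecting C6–C7, which opens the cyclopentanone ring C1–C8–C5–C6–C7 and leaves a monocyclic, twice-dearomatised acylphloroglucinol. The key step exploits that C1 and C5, the quaternary carbons flanking C8 in the six-membered ring, hold their substituents face to face: a CH2 radical on C1 (from CH2SePh) adds 5-exo to a 2-methylprop-1-enyl group on C5 and the tertiary radical is oxygenated. One operation closes the bridge, sets C6 and installs the tertiary alcohol.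

Key step: step 6

Remark (assumption): (2R)-2-methylbutanoic acid, tributyl(2-methylprop-1-en-1-yl)stannane and prenyl acetate are taken as catalogue compounds; all triketones are drawn as one enol tautomer.

Step 1
Reactants: 1 2-methylbenzene-1,3,5-triol; 2 (2R)-2-methylbutanoic acid
Product: 4 (2R)-2-methyl-1-(2,4,6-trihydroxy-3-methylphenyl)butan-1-one, via (2R)-2-methylbutanoyl chloride 3 (not isolated)
Conditions: 2, (COCl)2, DMF (cat.), CH2Cl2, 0 °C to rt; then 1, AlCl3, PhNO2–CH2Cl2, 0 °C to rt
Reagents that add atoms: none
Why: Friedel–Crafts C-acylation of the electron-rich triol should occur at one of its two equivalent free ring positions and stop there because the ketone deactivates the ring; the acid chloride is made and used at or below room temperature so that the stereocentre brought in with 2 is not enolised.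

Step 2
Reactants: 4 (2R)-2-methyl-1-(2,4,6-trihydroxy-3-methylphenyl)butan-1-one
Product: 6 2,4,6-trihydroxy-3-methyl-5-[(2R)-2-methylbutanoyl]benzaldehyde, via Vilsmeier iminium chloride 5 (not isolated)
Conditions: POCl3, DMF, EtOAc, 0 °C to rt; then H2O, 50 °C
Reagents that add atoms: N,N-dimethylformamide, CN(C)C=O; water, O
Why: Vilsmeier–Haack formylation should attack the only ring C–H that is left, and the aldehyde then serves as a removable blocking group that makes this carbon non-nucleophilic in step 3; no stereocentre is formed.

Step 3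
Reactants: 6 2,4,6-trihydroxy-3-methyl-5-[(2R)-2-methylbutanoyl]benzaldehyde; 7 tributyl(2-methylprop-1-en-1-yl)stannane
Product: 9 (5S)-2,4-dihydroxy-5-methyl-5-(2-methylprop-1-en-1-yl)-3-[(2R)-2-methylbutanoyl]-6-oxocyclohexa-1,3-diene-1-carbaldehyde, via triacetoxy(2-methylprop-1-en-1-yl)plumbane 8 (not isolated)
Conditions: 7, Pb(OAc)4, CHCl3, 40 °C; then 6, pyridine, 40 to 60 °C
Reagents that add atoms: none
Why: Tin–lead exchange should give the alkenyllead triacetate, which binds a phenol oxygen and couples at the ortho carbon (Pinhey-type organolead ligand coupling); only the methyl-bearing carbon is open because the other two ring carbons carry acyl groups, so the ring is dearomatised to the 5-methyl-5-alkenyl dienone, and since nothing controls the new quaternary centre, 9 is expected together with a similar amount of its C5 epimer, which is carried along until the separation in step 5.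

Step 4
Reactants: 9 (5S)-2,4-dihydroxy-5-methyl-5-(2-methylprop-1-en-1-yl)-3-[(2R)-2-methylbutanoyl]-6-oxocyclohexa-1,3-diene-1-carbaldehyde
Product: 11 (6S)-3,5-dihydroxy-6-methyl-6-(2-methylprop-1-en-1-yl)-4-[(2R)-2-methylbutanoyl]-2-[(phenylselanyl)methyl]cyclohexa-2,4-dien-1-one, via deformylated dienone 10 (not isolated)
Conditions: Et3N (cat.), THF–H2O, 50 °C; then (CH2O)n, PhSeH, 40 °C
Reagents that add atoms: formaldehyde, C=O; benzeneselenol, [SeH]c1ccccc1
Why: Water should cleave the formyl group from the 2-formyl-1,3-dione by retro-Claisen reaction, and the freed enol carbon then undergoes the Mannich-type three-component selenomethylation (Knoevenagel condensation with formaldehyde, then conjugate addition of the selenol to the 2-methylene-1,3-dione, as is well known for thiols); the quaternary centre is not touched.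

Step 5
Reactants: 11 (6S)-3,5-dihydroxy-6-methyl-6-(2-methylprop-1-en-1-yl)-4-[(2R)-2-methylbutanoyl]-2-[(phenylselanyl)methyl]cyclohexa-2,4-dien-1-one; 12 3-methylbut-2-en-1-yl acetate
Product: 13 (4S,6S)-3-hydroxy-4-methyl-4-(2-methylprop-1-en-1-yl)-2-[(2R)-2-methylbutanoyl]-6-(3-methylbut-2-en-1-yl)-6-[(phenylselanyl)methyl]cyclohex-2-ene-1,5-dione
Conditions: Pd2(dba)3·CHCl3 (2.5 mol %), DACH-phenyl bis(phosphine) ligand [N,N′-trans-cyclohexane-1,2-diylbis(2-diphenylphosphanylbenzamide)] (7.5 mol %, enantiomer as required for 13), Et3N, CH2Cl2, 0 °C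
Reagents that add atoms: none
Why: Pd-catalysed asymmetric allylic alkylation (Tsuji–Trost reaction) of the enolate should place the prenyl group, through its unhindered terminus, on the only carbon that is still nucleophilic (O-prenyl ethers re-ionise and funnel to carbon), and the chiral ligand is chosen to direct attack to the face that gives the (6S) prenyl-bearing quaternary centre; 11 thus gives 13, in which CH2SePh and the alkenyl group are cis, while the C-methyl epimer that accompanies 11 gives the trans diastereomer, which is removed by chromatography.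

Step 6
Reactants: 13 (4S,6S)-3-hydroxy-4-methyl-4-(2-methylprop-1-en-1-yl)-2-[(2R)-2-methylbutanoyl]-6-(3-methylbut-2-en-1-yl)-6-[(phenylselanyl)methyl]cyclohex-2-ene-1,5-dione
Product: 15 (1S,5S,6S)-4-hydroxy-6-(2-hydroxypropan-2-yl)-5-methyl-3-[(2R)-2-methylbutanoyl]-1-(3-methylbut-2-en-1-yl)bicyclo[3.2.1]oct-3-ene-2,8-dione, via tertiary hydroperoxide 14 (not isolated)
Conditions: Bu3SnH (slow addition), Et3B (cat.), dry air, toluene, 0 °C; then PPh3, rt
Reagents that add atoms: dioxygen, O=O
Why: The tributyltin radical abstracts the phenylselanyl group to give a primary radical on the CH2 attached to the prenyl-bearing quaternary carbon; this adds to the CH terminus of the 2-methylprop-1-enyl group on the methyl-bearing quaternary carbon, the tertiary radical is captured by O2, the peroxyl radical takes hydrogen from Bu3SnH, and PPh3 reduces hydroperoxide 14 to the alcohol. The closest known reaction type is the oxygenative radical cyclization of alkyl halides and selenides under tin hydride and air; the same tertiary radical is reached from the opposite side in oxidative radical cyclizations of dearomatised prenyl acylphloroglucinols. The ring that closes is the cyclopentanone C1–C8–C5–C6–C7, by 5-exo-trig attack, which turns the cyclohexenedione into the bicyclo[3.2.1]octane. The new stereocentre C6 is set in the bicyclic transition state: the CMe2 terminus should point away from the enolised three-carbon bridge (exo), because the endo orientation drives it into the π-face of C2–C3–C4, so C6–H ends endo. The step needs ring closure to outrun O2 capture of the primary radical and 1,2-acyl migration (Dowd–Beckwith ring enlargement), and O2 capture of the tertiary radical to outrun its 6-exo addition to the prenyl group; the first is secured by the cis, near-parallel placement of radical and alkene on the flattened ring (set in step 5), the second by working in air-saturated solution at 0 °C with slow hydride addition.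

**Compound list**

1 | 2-methylbenzene-1,3,5-triol | Cc1c(O)cc(O)cc1O | starting material
2 | (2R)-2-methylbutanoic acid | CC[C@@H](C)C(=O)O | starting material
3 | (2R)-2-methylbutanoyl chloride | CC[C@@H](C)C(=O)Cl | intermediate
4 | (2R)-2-methyl-1-(2,4,6-trihydroxy-3-methylphenyl)butan-1-one | CC[C@@H](C)C(=O)c1c(O)c(C)c(O)cc1O | intermediate
5 | N-{2,4,6-trihydroxy-3-methyl-5-[(2R)-2-methylbutanoyl]benzylidene}-N-methylmethanaminium chloride | CC[C@@H](C)C(=O)c1c(O)c(C)c(O)c(C=[N+](C)C)c1O.[Cl-] | intermediate
6 | 2,4,6-trihydroxy-3-methyl-5-[(2R)-2-methylbutanoyl]benzaldehyde | CC[C@@H](C)C(=O)c1c(O)c(C)c(O)c(C=O)c1O | intermediate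
7 | tributyl(2-methylprop-1-en-1-yl)stannane | CCCC[Sn](CCCC)(CCCC)C=C(C)C | starting material
8 | triacetoxy(2-methylprop-1-en-1-yl)plumbane (tetravalent lead) | CC(C)=C[Pb](OC(C)=O)(OC(C)=O)OC(C)=O | intermediate
9 | (5S)-2,4-dihydroxy-5-methyl-5-(2-methylprop-1-en-1-yl)-3-[(2R)-2-methylbutanoyl]-6-oxocyclohexa-1,3-diene-1-carbaldehyde (formed together with its C5 epimer) | CC[C@@H](C)C(=O)C1=C(O)[C@@](C=C(C)C)(C)C(=O)C(C=O)=C1O | intermediate
10 | (6S)-3,5-dihydroxy-6-methyl-6-(2-methylprop-1-en-1-yl)-4-[(2R)-2-methylbutanoyl]cyclohexa-2,4-dien-1-one | CC[C@@H](C)C(=O)C1=C(O)[C@@](C=C(C)C)(C)C(=O)C=C1O | intermediate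
11 | (6S)-3,5-dihydroxy-6-methyl-6-(2-methylprop-1-en-1-yl)-4-[(2R)-2-methylbutanoyl]-2-[(phenylselanyl)methyl]cyclohexa-2,4-dien-1-one (carried together with its C6 epimer) | CC[C@@H](C)C(=O)C1=C(O)[C@@](C=C(C)C)(C)C(=O)C(C[Se]c2ccccc2)=C1O | intermediate
12 | 3-methylbut-2-en-1-yl acetate (prenyl acetate) | CC(=O)OCC=C(C)C | starting material
13 | (4S,6S)-3-hydroxy-4-methyl-4-(2-methylprop-1-en-1-yl)-2-[(2R)-2-methylbutanoyl]-6-(3-methylbut-2-en-1-yl)-6-[(phenylselanyl)methyl]cyclohex-2-ene-1,5-dione | CC[C@@H](C)C(=O)C1=C(O)[C@@](C=C(C)C)(C)C(=O)[C@](CC=C(C)C)(C[Se]c2ccccc2)C1=O | intermediate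
14 | (1S,5S,6S)-6-(2-hydroperoxypropan-2-yl)-4-hydroxy-5-methyl-3-[(2R)-2-methylbutanoyl]-1-(3-methylbut-2-en-1-yl)bicyclo[3.2.1]oct-3-ene-2,8-dione | CC[C@@H](C)C(=O)C1=C(O)[C@@]2(C)C(=O)[C@](CC=C(C)C)(C[C@@H]2C(C)(C)OO)C1=O | intermediate
15 | (1S,5S,6S)-4-hydroxy-6-(2-hydroxypropan-2-yl)-5-methyl-3-[(2R)-2-methylbutanoyl]-1-(3-methylbut-2-en-1-yl)bicyclo[3.2.1]oct-3-ene-2,8-dione | CC[C@@H](C)C(=O)C1=C(O)[C@@]2(C)C(=O)[C@](CC=C(C)C)(C[C@@H]2C(C)(C)O)C1=O | target

**Step count and risks**

Total steps: 6. Longest linear sequence: 6 steps (1 and 2 to 15).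

Steps most likely to fail:

Step 6 (key step). What may go wrong: O2 captures the primary radical before it closes the ring, the radical undergoes 1,2-acyl migration with ring enlargement, or the tertiary radical adds 6-exo to the prenyl group instead of being oxygenated. The fallback closes the same bond by a cationic instead of a radical route; it sets out from 13 and comes back at 15. Oxidation at selenium (H2O2, THF, 0 °C) should give the (benzeneseleninyl)methyl compound F1, which has no β-hydrogen and cannot eliminate. TFAA and 2,6-lutidine in CH2Cl2 at −40 °C should then trigger a seleno-Pummerer ionisation to the selenium-stabilised carbenium ion at the CH2 group. The 2-methylprop-1-enyl group captures this ion 5-exo through its CH terminus, and the tertiary cation is taken up as trifluoroacetate and hydrolysed (aq NaHCO3) to the 7-(phenylselanyl) alcohol F2 (either C7 epimer). Bu3SnH and AIBN (benzene, 80 °C) then remove selenium to give 15.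

Step 3. What may go wrong: the ligand coupling may not take place on the strongly deactivated diacyl phenol, or tetravalent lead may oxidise the electron-rich ring instead of transferring the alkenyl group. The fallback builds the alkenyl group by thionium alkylation and sulfoxide elimination; it sets out from 6 and comes back at 9. Isobutyl phenyl sulfide is chlorinated with N-chlorosuccinimide (CCl4, rt) to 1-chloro-2-methylpropyl phenyl sulfide F3. With ZnBr2 in CH2Cl2 at 0 °C this should alkylate 6 at the methyl-bearing carbon through the thionium ion, giving the 1-(phenylsulfanyl)-2-methylpropyl dienone F4 as a mixture of diastereomers. NaIO4 (MeOH–H2O, 0 °C) gives the sulfoxide F5. Heating in toluene at 100 °C causes syn-elimination, which can only go towards the isopropyl CH because the ring carbon is quaternary, and gives 9 (again with its C5 epimer).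

Step 5. What may go wrong: poor facial discrimination at the new quaternary centre, inhibition of zerovalent palladium by the selenide, or loss of material to O-prenylation. The fallback replaces the π-allyl palladium electrophile by chiral ion-pair control; it sets out from 11 and comes back at 13 without any new compound. 11 is C-prenylated with prenyl bromide under asymmetric phase-transfer catalysis (N-(9-anthracenylmethyl)cinchonidinium or -cinchoninium bromide, whichever gives the 6S centre of 13; 50% aq KOH, toluene, −20 °C), a reaction type established for alkylative dearomatisation of acylphloroglucinols. The cis diastereomer 13 is separated as before.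

Further compounds

F1 | step 6 | (4S,6S)-6-[(benzeneseleninyl)methyl]-3-hydroxy-4-methyl-4-(2-methylprop-1-en-1-yl)-2-[(2R)-2-methylbutanoyl]-6-(3-methylbut-2-en-1-yl)cyclohex-2-ene-1,5-dione | CC[C@@H](C)C(=O)C1=C(O)[C@@](C=C(C)C)(C)C(=O)[C@](CC=C(C)C)(C[Se](=O)c2ccccc2)C1=O
F2 | step 6 | (1S,5S,6S)-4-hydroxy-6-(2-hydroxypropan-2-yl)-5-methyl-3-[(2R)-2-methylbutanoyl]-1-(3-methylbut-2-en-1-yl)-7-(phenylselanyl)bicyclo[3.2.1]oct-3-ene-2,8-dione (either C7 epimer) | CC[C@@H](C)C(=O)C1=C(O)[C@@]2(C)C(=O)[C@](CC=C(C)C)(C([Se]c3ccccc3)[C@@H]2C(C)(C)O)C1=O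
F3 | step 3 | 1-chloro-2-methylpropyl phenyl sulfide (racemic) | CC(C)C(Cl)Sc1ccccc1
F4 | step 3 | 2,4-dihydroxy-5-methyl-3-[(2R)-2-methylbutanoyl]-5-[2-methyl-1-(phenylsulfanyl)propyl]-6-oxocyclohexa-1,3-diene-1-carbaldehyde (mixture of diastereomers) | CC[C@@H](C)C(=O)C1=C(O)C(C)(C(Sc2ccccc2)C(C)C)C(=O)C(C=O)=C1O
F5 | step 3 | 5-[1-(benzenesulfinyl)-2-methylpropyl]-2,4-dihydroxy-5-methyl-3-[(2R)-2-methylbutanoyl]-6-oxocyclohexa-1,3-diene-1-carbaldehyde (mixture of diastereomers) | CC[C@@H](C)C(=O)C1=C(O)C(C)(C(S(=O)c2ccccc2)C(C)C)C(=O)C(C=O)=C1O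
F0 | step 5 | none | none
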